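## Structural features

The target (18 in the route) is built on one benzene ring with a 1,2,4 substitution pattern. The labels used here are C7 for the benzylic methylene, C8 for the quaternary oxirane carbon, C9 for the oxirane methylene and C10 for the exocyclic oxymethyl carbon. The ring carries an aryl ester oxygen (the (E)-2-methylbut-2-enoate, tiglate), C8 on the neighbouring ring carbon, and C7 as its isobutyrate para to C8. C8 is the only stereocentre, (R), and is fully substituted: ring carbon, oxirane oxygen, C9, and C10 bearing the second isobutyrate. Because C9 and C10 are both oxygen-bearing methylenes, the configuration at C8 is only the way these two arms are told apart. A group moving from one oxygen to the other would therefore give the mirror image. The fragile parts are the tertiary benzylic oxirane on an electron-rich ring (opened by acid and by an ortho phenol), the aryl ester (which tolerates no hydride, alkoxide or fluoride) and, less so, the two isobutyrates. The difficulty is to build quaternary C8 on the arene as one enantiomer and then to order the late steps so that three esters and the oxirane are installed without scrambling C9 and C10. The key step uses the fact that the ring carbon–C8 bond lies ortho to the phenolic oxygen, so a titanium-bound phenol can deliver a 2-oxo ester to exactly that carbon.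

## Logic of the disconnections

18 to 15 and 16 (through 17): the acyl–oxygen bond of the aryl tiglate is cut first. The aryl ester is the most electrophilic carbonyl group and would not survive the hydride, fluoride or base used elsewhere, so it must be the last bond made. This leaves a phenol and removes the only alkene. The forward acylation must be fast, basic and free of carboxylic acid, because 15 has a free phenol next to an acid-labile oxirane.

15 to 14: the phenol is returned to its allyl ether. The phenol has to be masked while a sulfonate is made and displaced, since a phenoxide would be sulfonylated or would close a dihydrobenzofuran. Allyl is chosen because zerovalent palladium removes it without acid, hydride or strong base. The scavenger must not open the oxirane.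

14 to 13: the O–C9 bond of the oxirane is cut, to a tertiary alcohol and a primary sulfonate. Closing the ring only after both isobutyrates are on means that it has to survive only two further steps. The base must form the tertiary alkoxide without transferring or cleaving an acyl group.

13 to 11 and 12, and 11 to 10: the two isobutyryl–oxygen bonds are cut, and the two primary hydroxyls are returned to silyl ethers. Both arms are unveiled and acylated together, so no selective acylation is needed. The fluoride source must be non-basic, so that the sulfonate is not displaced early, and mild enough to leave the tertiary benzylic carbinol alone.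

10 to 9 to 8: the sulfur–oxygen bond is cut and C9 is returned to the ester oxidation level. In 8 the two arms are an ester and a silyl ether, so C9 and C10 are distinguished by functional group and not by a selective reaction. The reduction and sulfonylation must not let the silyl group move from O10 to O9, which is why the bulky diphenylsilyl group is placed on C10.

8 to 7: the allyl–oxygen bond is cut. Allylation directly after the key step also stops the phenol from lactonising onto the neighbouring ester.

7 to 2 and 6: the ring carbon–C8 bond is cut. This is the convergent step: two achiral pieces of similar size, and C8 appears with all four substituents and with C9 and C10 already different. It requires ortho over para attack, the open ortho carbon over the flanked one, and one ketone face.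

2 to 1, and 6 to 4 (through 5) to 3: a silicon–oxygen bond is cut in each branch, and the ketone of 6 is traced to the methylene group of an acrylate by oxidative cleavage. Both branches end at commercial compounds. 2 is reached in one step if the aliphatic hydroxyl of 1 is silylated in preference to the phenol.

## Other disconnections considered

Alternative 1: The C8–C9 and C9–O bonds of the oxirane are cut, leading to aryl ketone A1, 1-[2-(allyloxy)-4-(tert-butyldimethylsilyloxymethyl)phenyl]-2-(tert-butyldimethylsilyloxy)ethanone. In the forward step a sulfoxonium methylide would add to the ketone under LaLi3(binaphthoxide)3 with an achiral phosphine oxide additive, and the betaine would close 3-exo-tet to oxirane A2.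
- In its favour: ring and stereocentre arise in one catalytic operation, C9 comes from a one-carbon reagent, and A1 is achiral, so nothing has to be kept differentiated before the key step.
- Against it here: the catalyst is best established for methyl ketones. In A1 it would have to distinguish an ortho-alkoxyaryl group from a silyloxymethyl group of similar size, and the α-oxygenated ketone has acidic protons that the ylide can remove. A1 also needs a regioselective ortho-acylation of its own.
- Comparison: on step economy Alternative 1 is the better plan, since sulfonylation and ring closure disappear. The two plans are equal in the endgame (deallylation, tigloylation). On mechanism the chosen plan has the tighter organisation, a chelated 1,2-dicarbonyl attacked by a tethered nucleophile, against an unchelated ketone with two bulky flanks.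

Alternative 2: The acyl–oxygen bond of the C10 isobutyrate is cut, leading to the achiral triol A3, 3-(allyloxy)-4-(1,2,3-trihydroxypropan-2-yl)benzyl isobutyrate. In the forward step CuCl2 with a chiral bis(oxazoline) would bind the tertiary hydroxyl and one enantiotopic primary hydroxyl, and an isobutyryl donor would acylate that oxygen to give monoester A4.
- In its favour: the stereo-defining step installs an ester that the target needs, C10 needs no protecting group, and A3 requires no asymmetric carbon–carbon bond formation.
- Against it here: desymmetrisation of this kind is best known with aroyl donors and small groups at the carbinol. A hindered ortho-alkoxyaryl carbinol with an aliphatic acyl donor is a stretch. A4 is configurationally fragile, because a 1,3 acyl shift from O10 to O9 is degenerate and gives the enantiomer, so it would have to be sulfonylated at once. Over-acylation gives an achiral diester, and the C7 ester must already be in A3, which limits how the triol can be made.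
- Comparison: in step and atom economy Alternative 2 is the better plan. Both plans rely equally on one catalytic metal–ligand complex for the stereocentre. In robustness the chosen plan is stronger, because it stores the stereochemical information as an ester and a bulky silyl ether that cannot exchange places.

Alternative 3: The C8–O bond of the tertiary carbinol is cut, leading to the racemic cyclic carbonate A5, 4-[2-(4-methoxybenzyloxy)-4-(tert-butyldimethylsilyloxymethyl)phenyl]-4-vinyl-1,3-dioxolan-2-one. In the forward step zerovalent palladium from Pd2(dba)3 with a chiral phosphoramidite would ionise the carbonate with loss of carbon dioxide, and water would attack the aryl-bearing allyl terminus to give vinyl glycol A6.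
- In its favour: the step is stereoconvergent, so racemic material is used in full. Aryl-substituted carbonates are the best-studied substrates of this reaction, and the conditions are mild.
- Against it here: the ortho substituent is expected to hinder attack at the internal terminus. An allyl ether cannot be present, so a 4-methoxybenzyl group is needed, and its later removal must spare the oxirane. The product has one carbon too many. With the configuration of A6, its hydroxymethyl group must become C9 and the vinyl group must be cleaved and reduced to C10. This adds about three steps.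
- Comparison: Alternative 3 is the equal or the better of the chosen plan in the maturity of its precedent for aryl-substituted tertiary centres and in tolerating a racemic precursor. It is weaker in step and redox economy. It forms only a carbon–oxygen bond, so the carbon skeleton must be assembled beforehand, whereas the chosen plan forms the skeleton and the stereocentre together.

Key step: step 4

Remark on the chemistry: the sense of induction is assumed to follow that of (R)-BINOL–titanium complexes of glyoxylates (Re-face attack); if the other face is preferred, (S)-BINOL is used and nothing else changes.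

## Route

Step 1
Reactants: 1 3-hydroxybenzyl alcohol
Product: 2 3-[(tert-butyldimethylsilyloxy)methyl]phenol
Conditions: TBSCl (1.05 equiv), imidazole, DMF, 0 °C
Reagents that add atoms: tert-butyldimethylsilyl chloride, CC(C)(C)[Si](C)(C)Cl
Why: Selective O-silylation: with one equivalent of silyl chloride the primary benzylic hydroxyl should react faster than the less nucleophilic phenol, and any aryl silyl ether formed is the more labile one.

Step 2
Reactants: 3 ethyl 2-(hydroxymethyl)acrylate
Product: 4 ethyl 2-[(tert-butyldiphenylsilyloxy)methyl]prop-2-enoate
Conditions: TBDPSCl, imidazole, CH2Cl2, 0 °C to rt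
Reagents that add atoms: tert-butyldiphenylsilyl chloride, CC(C)(C)[Si](Cl)(c1ccccc1)c1ccccc1
Why: Standard silylation of a primary allylic alcohol; the bulky diphenylsilyl group should resist the Lewis acid of step 4 and O-to-O migration in steps 5 to 7, where it is the label that keeps C10 distinct from C9.

Step 3
Reactants: 4 ethyl 2-[(tert-butyldiphenylsilyloxy)methyl]prop-2-enoate
Product: 6 ethyl 3-(tert-butyldiphenylsilyloxy)-2-oxopropanoate, via trioxolane ozonide 5 (not isolated)
Conditions: O3, CH2Cl2, −78 °C; then Me2S, −78 °C to rt
Reagents that add atoms: ozone, [O-][O+]=O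
Why: Ozonolysis with reductive work-up: cycloaddition and rearrangement give ozonide 5, which dimethyl sulfide reduces to the 2-oxo ester with loss of the methylene carbon as formaldehyde.

Step 4
Reactants: 2 3-[(tert-butyldimethylsilyloxy)methyl]phenol; 6 ethyl 3-(tert-butyldiphenylsilyloxy)-2-oxopropanoate
Product: 7 ethyl (S)-2-hydroxy-2-[2-hydroxy-4-(tert-butyldimethylsilyloxymethyl)phenyl]-3-(tert-butyldiphenylsilyloxy)propanoate
Conditions: Ti(OiPr)4 (10 mol %), (R)-BINOL (11 mol %), 4 Å molecular sieves, toluene, 0 °C, 6 added slowly
Reagents that add atoms: none
Why: Ligand exchange should place phenol 2 on the BINOL-bound titanium alkoxide, while oxo ester 6 binds the same metal through its ketone and ester carbonyl oxygens as a five-membered chelate. The ortho carbon C6 of the titanium phenolate then attacks the activated ketone carbon through a six-membered cyclic transition state (titanium, phenolate oxygen, C1, C6, ketone carbon, ketone oxygen), and loss of the ring proton restores the arene. This is an ortho-directed Friedel–Crafts hydroxyalkylation, and its closest known relatives are the chiral titanium alkoxide catalysed reactions of phenols with pyruvates and trifluoropyruvate. No ring is closed. The new stereocentre C8 is controlled by the BINOL ligand, which shields one face of the chelated ketone so that the arene adds to the Re face, giving the (S) descriptor of 7. Ortho rather than para attack is secured by the metal tether, since only an ortho carbon can reach the bound ketone. Of the two ortho carbons, C6 is taken because C2 is flanked by the silyloxymethyl group, and C6 is also para to that alkyl donor. The bulky, weakly basic silyl ether of 6 should not compete with the dicarbonyl chelate, and C9 (ester) and C10 (silyl ether) leave the step already differentiated.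

Step 5
Reactants: 7 ethyl (S)-2-hydroxy-2-[2-hydroxy-4-(tert-butyldimethylsilyloxymethyl)phenyl]-3-(tert-butyldiphenylsilyloxy)propanoate
Product: 8 ethyl (S)-2-[2-(allyloxy)-4-(tert-butyldimethylsilyloxymethyl)phenyl]-2-hydroxy-3-(tert-butyldiphenylsilyloxy)propanoate
Conditions: allyl bromide, K2CO3, DMF, rt
Reagents that add atoms: allyl bromide, C=CCBr
Why: Williamson ether synthesis: only the phenol is acidic enough for K2CO3, so the tertiary hydroxyl stays free; capping the phenol also stops lactonisation onto the ester.

Step 6
Reactants: 8 ethyl (S)-2-[2-(allyloxy)-4-(tert-butyldimethylsilyloxymethyl)phenyl]-2-hydroxy-3-(tert-butyldiphenylsilyloxy)propanoate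
Product: 9 (R)-2-[2-(allyloxy)-4-(tert-butyldimethylsilyloxymethyl)phenyl]-3-(tert-butyldiphenylsilyloxy)propane-1,2-diol
Conditions: LiBH4, THF, 0 °C to rt
Reagents that add atoms: none
Why: Hydride reduction of an ester: LiBH4 reduces the α-hydroxy ester to the primary alcohol C9 and should leave silyl and allyl ethers alone; C8 is untouched, and the descriptor changes from S to R only because the priorities change.

Step 7
Reactants: 9 (R)-2-[2-(allyloxy)-4-(tert-butyldimethylsilyloxymethyl)phenyl]-3-(tert-butyldiphenylsilyloxy)propane-1,2-diol
Product: 10 (S)-2-[2-(allyloxy)-4-(tert-butyldimethylsilyloxymethyl)phenyl]-3-(tert-butyldiphenylsilyloxy)-2-hydroxypropyl 4-methylbenzenesulfonate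
Conditions: TsCl, pyridine, DMAP (cat.), CH2Cl2, 0 °C to rt
Reagents that add atoms: 4-toluenesulfonyl chloride, Cc1ccc(cc1)S(Cl)(=O)=O
Why: Selective sulfonylation: the primary hydroxyl reacts while the tertiary benzylic hydroxyl is too hindered, and pyridine is too weak a base to close the oxirane early; the descriptor returns to S by priority change only.

Step 8
Reactants: 10 (S)-2-[2-(allyloxy)-4-(tert-butyldimethylsilyloxymethyl)phenyl]-3-(tert-butyldiphenylsilyloxy)-2-hydroxypropyl 4-methylbenzenesulfonate
Product: 11 (S)-2-[2-(allyloxy)-4-(hydroxymethyl)phenyl]-2,3-dihydroxypropyl 4-methylbenzenesulfonate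
Conditions: HF·pyridine, pyridine, THF, 0 °C to rt
Reagents that add atoms: none
Why: Fluoride-mediated silyl ether cleavage under buffered, non-basic conditions: both silyl ethers should fall while no alkoxide is formed that could displace the sulfonate; C9 stays marked by its sulfonate, so the freed C10 hydroxyl cannot be confused with it.

Step 9
Reactants: 11 (S)-2-[2-(allyloxy)-4-(hydroxymethyl)phenyl]-2,3-dihydroxypropyl 4-methylbenzenesulfonate; 12 isobutyric anhydride
Product: 13 (S)-2-[2-(allyloxy)-4-(isobutyryloxymethyl)phenyl]-2-hydroxy-3-(tosyloxy)propyl isobutyrate
Conditions: 12 (2.5 equiv), pyridine, DMAP (cat.), CH2Cl2, 0 °C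
Reagents that add atoms: isobutyric anhydride (12), CC(C)C(=O)OC(=O)C(C)C
Why: DMAP-catalysed acylation of the two primary hydroxyls; the tertiary hydroxyl should be inert at 0 °C and the sulfonate cannot migrate.

Step 10
Reactants: 13 (S)-2-[2-(allyloxy)-4-(isobutyryloxymethyl)phenyl]-2-hydroxy-3-(tosyloxy)propyl isobutyrate
Product: 14 [(R)-2-[2-(allyloxy)-4-(isobutyryloxymethyl)phenyl]oxiran-2-yl]methyl isobutyrate
Conditions: DBU, CH2Cl2, 0 °C to rt
Reagents that add atoms: none
Why: Intramolecular Williamson etherification (3-exo-tet): the tertiary oxygen, deprotonated by the non-nucleophilic amidine, displaces the primary tosylate at C9; no bond to C8 is broken, so the configuration is kept and the descriptor becomes R as in the target.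

Step 11
Reactants: 14 [(R)-2-[2-(allyloxy)-4-(isobutyryloxymethyl)phenyl]oxiran-2-yl]methyl isobutyrate
Product: 15 [(R)-2-[2-hydroxy-4-(isobutyryloxymethyl)phenyl]oxiran-2-yl]methyl isobutyrate
Conditions: Pd(PPh3)4 (5 mol %), morpholine, THF, 0 °C to rt; used at once
Reagents that add atoms: none
Why: Tsuji–Trost deallylation: zerovalent palladium ionises the allyl aryl ether to a π-allyl complex and the phenoxide, and morpholine takes up the allyl group; the isobutyrates and the non-allylic oxirane should be untouched at this temperature.

Step 12
Reactants: 15 [(R)-2-[2-hydroxy-4-(isobutyryloxymethyl)phenyl]oxiran-2-yl]methyl isobutyrate; 16 tiglic acid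
Product: 18 5-(isobutyryloxymethyl)-2-[(R)-2-(isobutyryloxymethyl)oxiran-2-yl]phenyl (E)-2-methylbut-2-enoate (CNP0189152.1), via tiglic 2,4,6-trichlorobenzoic anhydride 17 (not isolated)
Conditions: 16, 2,4,6-trichlorobenzoyl chloride, Et3N, toluene, rt; then 15, DMAP, 0 °C to rt
Reagents that add atoms: tiglic acid (16), C/C=C(\C)C(=O)O
Why: Yamaguchi esterification: the acid is first turned into mixed anhydride 17, so the oxirane never meets free carboxylic acid; DMAP then transfers the less hindered tigloyl group to the phenol, and the E geometry is not touched.

## Compound list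

1 | 3-hydroxybenzyl alcohol | OCc1cccc(O)c1 | starting material
2 | 3-[(tert-butyldimethylsilyloxy)methyl]phenol | Oc1cccc(CO[Si](C)(C)C(C)(C)C)c1 | intermediate
3 | ethyl 2-(hydroxymethyl)acrylate | C=C(CO)C(=O)OCC | starting material
4 | ethyl 2-[(tert-butyldiphenylsilyloxy)methyl]prop-2-enoate | C=C(CO[Si](c1ccccc1)(c1ccccc1)C(C)(C)C)C(=O)OCC | intermediate
5 | ethyl 3-[(tert-butyldiphenylsilyloxy)methyl]-1,2,4-trioxolane-3-carboxylate (ozonide, racemic, not isolated) | CCOC(=O)C1(CO[Si](c2ccccc2)(c2ccccc2)C(C)(C)C)OCOO1 | intermediate
6 | ethyl 3-(tert-butyldiphenylsilyloxy)-2-oxopropanoate | CCOC(=O)C(=O)CO[Si](c1ccccc1)(c1ccccc1)C(C)(C)C | intermediate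
7 | ethyl (S)-2-hydroxy-2-[2-hydroxy-4-(tert-butyldimethylsilyloxymethyl)phenyl]-3-(tert-butyldiphenylsilyloxy)propanoate | Oc1cc(CO[Si](C)(C)C(C)(C)C)ccc1[C@](O)(CO[Si](c1ccccc1)(c1ccccc1)C(C)(C)C)C(=O)OCC | intermediate
8 | ethyl (S)-2-[2-(allyloxy)-4-(tert-butyldimethylsilyloxymethyl)phenyl]-2-hydroxy-3-(tert-butyldiphenylsilyloxy)propanoate | C=CCOc1cc(CO[Si](C)(C)C(C)(C)C)ccc1[C@](O)(CO[Si](c1ccccc1)(c1ccccc1)C(C)(C)C)C(=O)OCC | intermediate
9 | (R)-2-[2-(allyloxy)-4-(tert-butyldimethylsilyloxymethyl)phenyl]-3-(tert-butyldiphenylsilyloxy)propane-1,2-diol | C=CCOc1cc(CO[Si](C)(C)C(C)(C)C)ccc1[C@](O)(CO[Si](c1ccccc1)(c1ccccc1)C(C)(C)C)CO | intermediate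
10 | (S)-2-[2-(allyloxy)-4-(tert-butyldimethylsilyloxymethyl)phenyl]-3-(tert-butyldiphenylsilyloxy)-2-hydroxypropyl 4-methylbenzenesulfonate | C=CCOc1cc(CO[Si](C)(C)C(C)(C)C)ccc1[C@](O)(CO[Si](c1ccccc1)(c1ccccc1)C(C)(C)C)COS(=O)(=O)c1ccc(C)cc1 | intermediate
11 | (S)-2-[2-(allyloxy)-4-(hydroxymethyl)phenyl]-2,3-dihydroxypropyl 4-methylbenzenesulfonate | C=CCOc1cc(CO)ccc1[C@](O)(CO)COS(=O)(=O)c1ccc(C)cc1 | intermediate
12 | isobutyric anhydride | CC(C)C(=O)OC(=O)C(C)C | starting material
13 | (S)-2-[2-(allyloxy)-4-(isobutyryloxymethyl)phenyl]-2-hydroxy-3-(tosyloxy)propyl isobutyrate | C=CCOc1cc(COC(=O)C(C)C)ccc1[C@](O)(COC(=O)C(C)C)COS(=O)(=O)c1ccc(C)cc1 | intermediate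
14 | [(R)-2-[2-(allyloxy)-4-(isobutyryloxymethyl)phenyl]oxiran-2-yl]methyl isobutyrate | C=CCOc1cc(COC(=O)C(C)C)ccc1[C@]1(COC(=O)C(C)C)CO1 | intermediate
15 | [(R)-2-[2-hydroxy-4-(isobutyryloxymethyl)phenyl]oxiran-2-yl]methyl isobutyrate | Oc1cc(COC(=O)C(C)C)ccc1[C@]1(COC(=O)C(C)C)CO1 | intermediate
16 | tiglic acid, (E)-2-methylbut-2-enoic acid | C/C=C(\C)C(=O)O | starting material
17 | tiglic 2,4,6-trichlorobenzoic anhydride (not isolated) | C/C=C(\C)C(=O)OC(=O)c1c(Cl)cc(Cl)cc1Cl | intermediate
18 | 5-(isobutyryloxymethyl)-2-[(R)-2-(isobutyryloxymethyl)oxiran-2-yl]phenyl (E)-2-methylbut-2-enoate (CNP0189152.1) | C/C=C(\C)C(=O)Oc1cc(COC(=O)C(C)C)ccc1[C@]1(COC(=O)C(C)C)CO1 | target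

## Step count and least certain steps

Total step count: 12. Longest linear sequence: 11 steps (from 3 through steps 2 to 12); the branch from 1 joins at step 4 after one step.

Step 4 (key step). The most likely failure is poor facial selectivity together with slow turnover. The ketone carries two bulky groups, and the product, a phenol and α-hydroxy ester, can hold on to titanium, leaving room for a less selective background pathway. Fallback, auxiliary control in place of catalyst control, setting out from 2 and 6 and returning at 9:
- 6 is transesterified with menthol (enantiomer chosen for the (S) configuration at C8 of F2; Ti(OEt)4 cat., toluene, 90 °C, ethanol distilled off) to menthyl 3-(tert-butyldiphenylsilyloxy)-2-oxopropanoate F1.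
- 2 and F1 are combined with one equivalent of TiCl(OiPr)3 (CH2Cl2, −20 °C). The same ortho-selective hydroxyalkylation should give the menthyl hydroxy ester F2, whose diastereomers are separable by chromatography or crystallisation, so C8 no longer depends on a catalyst.
- Allylation as in step 5 gives the menthyl ester allyl ether F3, and LiBH4 as in step 6 removes the auxiliary reductively and delivers 9.

Step 11. The likely failure is opening or isomerisation of the oxirane once the ortho phenol is free, by phenol-assisted ionisation of the C8–O bond or attack of the amine scavenger, and loss on handling. Fallback, hydrostannolysis with capture in the same flask, setting out from 14 and returning at 18: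
- Pd(PPh3)4 (cat.) and Bu3SnH in CH2Cl2 cleave the allyl ether to the tributylstannyl phenoxide F4, which is not isolated.
- 17, made beforehand from 16, and DMAP are added and acylate the tin phenoxide directly to 18, so the free phenol never exists beside the oxirane.

Step 10. The likely failure is acyl transfer from O10 to the tertiary alkoxide, followed by closure of the freed C10 oxygen to an oxetane, or a sluggish ring closure, because the alkoxide sits next to an ester carbonyl. Fallback, ring closure before the esters are present, setting out from 10 and returning at 14 (this also bypasses the acidic fluoride of step 8):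
- K2CO3 in methanol closes 10 to the bis-silyl oxirane F5.
- Bu4NF buffered with acetic acid in THF removes both silyl groups to give the epoxy diol F6.
- F6 is acylated at once with 12 (pyridine, DMAP) to 14.

Step 1. The likely failure is competing silylation of the phenolic oxygen, since phenols also react with silyl chlorides and imidazole. Fallback, protect both and release one, setting out from 1 and returning at 2:
- 1 is silylated twice (TBSCl, imidazole, DMF) to the bis-silyl ether F7.
- The more labile aryl silyl ether is cleaved selectively with K2CO3 in methanol to give 2.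

## Further compounds

F1 | step 4 | menthyl 3-(tert-butyldiphenylsilyloxy)-2-oxopropanoate (hand of the menthyl group not drawn in F1 to F3) | CC1CCC(C(C1)OC(=O)C(=O)CO[Si](c1ccccc1)(c1ccccc1)C(C)(C)C)C(C)C
F2 | step 4 | menthyl (S)-2-hydroxy-2-[2-hydroxy-4-(tert-butyldimethylsilyloxymethyl)phenyl]-3-(tert-butyldiphenylsilyloxy)propanoate | CC1CCC(C(C1)OC(=O)[C@@](O)(CO[Si](c1ccccc1)(c1ccccc1)C(C)(C)C)c1ccc(CO[Si](C)(C)C(C)(C)C)cc1O)C(C)C
F3 | step 4 | menthyl (S)-2-[2-(allyloxy)-4-(tert-butyldimethylsilyloxymethyl)phenyl]-2-hydroxy-3-(tert-butyldiphenylsilyloxy)propanoate | CC1CCC(C(C1)OC(=O)[C@@](O)(CO[Si](c1ccccc1)(c1ccccc1)C(C)(C)C)c1ccc(CO[Si](C)(C)C(C)(C)C)cc1OCC=C)C(C)C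
F4 | step 11 | [(R)-2-[4-(isobutyryloxymethyl)-2-(tributylstannyloxy)phenyl]oxiran-2-yl]methyl isobutyrate | CCCC[Sn](CCCC)(CCCC)Oc1cc(COC(=O)C(C)C)ccc1[C@]1(COC(=O)C(C)C)CO1
F5 | step 10 | tert-butyl{[(R)-2-[2-(allyloxy)-4-(tert-butyldimethylsilyloxymethyl)phenyl]oxiran-2-yl]methoxy}diphenylsilane | C=CCOc1cc(CO[Si](C)(C)C(C)(C)C)ccc1[C@]1(CO[Si](c2ccccc2)(c2ccccc2)C(C)(C)C)CO1
F6 | step 10 | [(S)-2-[2-(allyloxy)-4-(hydroxymethyl)phenyl]oxiran-2-yl]methanol (same spatial arrangement as 14) | C=CCOc1cc(CO)ccc1[C@]1(CO)CO1
F7 | step 1 | tert-butyl{3-[(tert-butyldimethylsilyloxy)methyl]phenoxy}dimethylsilane | CC(C)(C)[Si](C)(C)OCc1cccc(O[Si](C)(C)C(C)(C)C)c1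
A1 | alternative 1 | 1-[2-(allyloxy)-4-(tert-butyldimethylsilyloxymethyl)phenyl]-2-(tert-butyldimethylsilyloxy)ethanone | C=CCOc1cc(CO[Si](C)(C)C(C)(C)C)ccc1C(=O)CO[Si](C)(C)C(C)(C)C
A2 | alternative 1 | (R)-2-[2-(allyloxy)-4-(tert-butyldimethylsilyloxymethyl)phenyl]-2-(tert-butyldimethylsilyloxymethyl)oxirane | C=CCOc1cc(CO[Si](C)(C)C(C)(C)C)ccc1[C@]1(CO[Si](C)(C)C(C)(C)C)CO1
A3 | alternative 2 | 3-(allyloxy)-4-(1,2,3-trihydroxypropan-2-yl)benzyl isobutyrate | C=CCOc1cc(COC(=O)C(C)C)ccc1C(O)(CO)CO
A4 | alternative 2 | (R)-2-[2-(allyloxy)-4-(isobutyryloxymethyl)phenyl]-2,3-dihydroxypropyl isobutyrate | C=CCOc1cc(COC(=O)C(C)C)ccc1[C@](O)(COC(=O)C(C)C)CO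
A5 | alternative 3 | 4-[2-(4-methoxybenzyloxy)-4-(tert-butyldimethylsilyloxymethyl)phenyl]-4-vinyl-1,3-dioxolan-2-one (racemic) | COc1ccc(COc2cc(CO[Si](C)(C)C(C)(C)C)ccc2C2(C=C)COC(=O)O2)cc1
A6 | alternative 3 | (R)-2-[2-(4-methoxybenzyloxy)-4-(tert-butyldimethylsilyloxymethyl)phenyl]but-3-ene-1,2-diol | COc1ccc(COc2cc(CO[Si](C)(C)C(C)(C)C)ccc2[C@](O)(C=C)CO)cc1
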